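**Plan**

1. Positions are numbered as in naphthalen-2(3H)-one: ring B is C1–C2(=O)–C3(OH)–C4–C4a(Me)–C8a, ring A is C4a–C5(Me)–C6(O-acyl)–C7=C8–C8a.
2. Retrosynthesis: cut the C6–O ester bond (side-chain acid 28), then the C3–O bond (Rubottom), then C1–C2 and C4–C4a together; a CO2t-Bu group on C1 is a temporary activating group.
3. Enabling feature: the C8a=C1–C2=O enone, the C7=C8 double bond and the quaternary C4a are what the trienolate C4=C3–C2(O–)=C1–C8a=C4a gives when C4 closes onto C4a; C7=C8 is a spectator that blocks C8.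
4. Forward: ring A first (cyclohexenone 7), dienyl triflate, Negishi coupling to dienylacetate 10, one-pot acylation/ring closure that builds ring B as the dienone, then C3 oxidation, decarboxylation, PMB removal, esterification, desilylation.
5. Stereochemistry: an asymmetric conjugate addition sets a relay centre (the future C4a), which fixes C5 (trans methylation) and C6 (cis reduction). The relay is erased in the dienyl triflate and C4a is reset by C5 in the ring closure. C3 is set anti to the angular methyl; C6′/C7′ come from an Evans syn aldol.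

Key step: step 8

**Route**

Step 1
Reactants: 1 1,4-dioxaspiro[4.5]dec-6-en-8-one
Product: 3 (6R,7R)-6,7-dimethyl-1,4-dioxaspiro[4.5]decan-8-one, via bromomagnesium enolate 2 (not isolated)
Conditions: MeMgBr, CuBr·SMe2 (5 mol %), Josiphos-type ferrocenyl diphosphine (6 mol %), t-BuOMe, −75 °C; then MeI, DMPU, −75 → 0 °C
Reagents that add atoms: methylmagnesium bromide, C[Mg]Br; iodomethane, CI
Why: copper-catalysed asymmetric conjugate addition sets C6 (the ligand antipode is chosen that gives 6R), and the enolate is methylated anti to the new methyl group, so the trans product (also the thermodynamic one) fixes C7 from C6.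

Step 2
Reactants: 3 (6R,7R)-6,7-dimethyl-1,4-dioxaspiro[4.5]decan-8-one
Product: 4 (6R,7R,8S)-6,7-dimethyl-1,4-dioxaspiro[4.5]decan-8-ol
Conditions: LiBH(s-Bu)3, THF, −78 °C; aqueous work-up
Reagents that add atoms: none
Why: diastereoselective ketone reduction in which the bulky hydride attacks equatorially on the chair with both methyl groups equatorial, which should give the axial alcohol cis to the C7 methyl group, as for 2-methylcyclohexanone.

Step 3
Reactants: 4 (6R,7R,8S)-6,7-dimethyl-1,4-dioxaspiro[4.5]decan-8-ol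
Product: 5 (6R,7R,8S)-8-[(4-methoxybenzyl)oxy]-6,7-dimethyl-1,4-dioxaspiro[4.5]decane
Conditions: NaH, 4-methoxybenzyl chloride, Bu4NI (cat.), DMF, 0 → 23 °C
Reagents that add atoms: 4-methoxybenzyl chloride, COc1ccc(CCl)cc1
Why: Williamson ether synthesis that puts on the later ring A oxygen a group stable to strong base and removable beside silyl ethers.

Step 4
Reactants: 5 (6R,7R,8S)-8-[(4-methoxybenzyl)oxy]-6,7-dimethyl-1,4-dioxaspiro[4.5]decane
Product: 6 (2R,3R,4S)-4-[(4-methoxybenzyl)oxy]-2,3-dimethylcyclohexan-1-one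
Conditions: 1 M HCl, THF, 23 °C
Reagents that add atoms: water, O
Why: acetal hydrolysis under conditions that leave the benzylic ether intact; epimerisation at C2 would be harmless because this centre is made planar in step 6.

Step 5
Reactants: 6 (2R,3R,4S)-4-[(4-methoxybenzyl)oxy]-2,3-dimethylcyclohexan-1-one
Product: 7 (4S,5R,6R)-4-[(4-methoxybenzyl)oxy]-5,6-dimethylcyclohex-2-en-1-one
Conditions: LiN(i-Pr)2, THF, −78 °C; then N-tert-butylbenzenesulfinimidoyl chloride, −78 °C
Reagents that add atoms: none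
Why: Mukaiyama dehydrogenation of the kinetic lithium enolate, which forms at the CH2 group and not at the methyl-bearing methine, should place the double bond at the future C7=C8.

Step 6
Reactants: 7 (4S,5R,6R)-4-[(4-methoxybenzyl)oxy]-5,6-dimethylcyclohex-2-en-1-one
Product: 8 (3R,4S)-4-[(4-methoxybenzyl)oxy]-2,3-dimethylcyclohexa-1,5-dien-1-yl trifluoromethanesulfonate
Conditions: LiN(i-Pr)2, THF, −78 °C; then PhNTf2, −78 → 0 °C
Reagents that add atoms: N-phenylbis(trifluoromethanesulfonimide), O=S(=O)(N(c1ccccc1)S(=O)(=O)C(F)(F)F)C(F)(F)F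
Why: enol triflate formation from the kinetic cross-conjugated enolate (the only α′-hydrogen of the enone is removed) should give one regioisomer of the dienyl triflate and erases the relay centre.

Step 7
Reactants: 8 (3R,4S)-4-[(4-methoxybenzyl)oxy]-2,3-dimethylcyclohexa-1,5-dien-1-yl trifluoromethanesulfonate; 9 (2-tert-butoxy-2-oxoethyl)zinc bromide
Product: 10 tert-butyl 2-[(3R,4S)-4-[(4-methoxybenzyl)oxy]-2,3-dimethylcyclohexa-1,5-dien-1-yl]acetate
Conditions: Pd(PPh3)4 (5 mol %), THF, 60 °C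
Reagents that add atoms: none
Why: Negishi coupling of an alkenyl triflate with a Reformatsky reagent should give the β,γ-unsaturated ester with the diene in place, so that C1 carries the activating ester and can be deprotonated without ambiguity.

Step 8
Reactants: 10 tert-butyl 2-[(3R,4S)-4-[(4-methoxybenzyl)oxy]-2,3-dimethylcyclohexa-1,5-dien-1-yl]acetate; 11 acryloyl chloride
Product: 14 tert-butyl (4aR,5R,6S)-2-[(tert-butyldimethylsilyl)oxy]-6-[(4-methoxybenzyl)oxy]-4a,5-dimethyl-4,4a,5,6-tetrahydronaphthalene-1-carboxylate, via keto ester 12 (not isolated), via lithium enolate 13 (not isolated)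
Conditions: LiN(i-Pr)2 (1.05 equiv), THF, −78 °C; enolate added to 11 (1.1 equiv), −78 °C; LiN(SiMe3)2 (1.3 equiv), −78 → 23 °C; then TBSOTf, −78 °C
Reagents that add atoms: tert-butyldimethylsilyl trifluoromethanesulfonate, CC(C)(C)[Si](C)(C)OS(=O)(=O)C(F)(F)F
Why: Proposed new method: the lithium enolate of 10 is acylated at its α-carbon C1 by 11 to give keto ester 12 (new C1–C2 bond); the second base then forms a doubly stabilised enolate whose charge reaches C4a through the C8a=C4a double bond, C4a adds to the vinyl ketone terminus C4 (new C4–C4a bond), and the ketone enolate 13 so formed is silylated on oxygen. The closest known reaction types are the acylation/Michael [3+3] annulation of enaminones with acryloyl chloride (aza-annulation), the Michael–Claisen synthesis of cyclohexane-1,3-diones and carbanion-accelerated 6π-electrocyclisation; an all-carbon version on an ester dienolate is not known. Ring B closes by a 6-endo-trig vinylogous Michael addition, which is at the same time a thermally allowed disrotatory 6π closure of the trienolate C4=C3–C2(O–)=C1–C8a=C4a. The quaternary centre C4a is controlled by the neighbouring C5 methyl group, which should sit pseudoaxial on the cyclohexadiene to avoid allylic strain with the C4a methyl and so sends C4 to the opposite face, leaving the two methyl groups cis. The step needs C- over O-acylation (lithium enolate in THF without polar additives, inverse addition), closure at C4a and not at an enolate oxygen (O-closure is reversible, C–C formation is not, and C8 is blocked by the C7=C8 double bond), and an untouched C6 centre (aprotic medium, enolate trapped cold).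

Step 9
Reactants: 14 tert-butyl (4aR,5R,6S)-2-[(tert-butyldimethylsilyl)oxy]-6-[(4-methoxybenzyl)oxy]-4a,5-dimethyl-4,4a,5,6-tetrahydronaphthalene-1-carboxylate
Product: 16 tert-butyl (3R,4aR,5R,6S)-3-[(tert-butyldimethylsilyl)oxy]-6-[(4-methoxybenzyl)oxy]-4a,5-dimethyl-2-oxo-2,3,4,4a,5,6-hexahydronaphthalene-1-carboxylate, via silyloxy epoxide 15 (not isolated)
Conditions: mCPBA, NaHCO3, CH2Cl2, −20 → 0 °C
Reagents that add atoms: 3-chloroperoxybenzoic acid, OOC(=O)c1cccc(Cl)c1
Why: Rubottom oxidation in which the electron-rich silyl enol ether (the other double bonds are conjugated to the ester) is epoxidised anti to the axial C4a methyl group and 1,4-silyl migration should give the equatorial 3R silyloxy ketone, which is also the thermodynamic epimer.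

Step 10
Reactants: 16 tert-butyl (3R,4aR,5R,6S)-3-[(tert-butyldimethylsilyl)oxy]-6-[(4-methoxybenzyl)oxy]-4a,5-dimethyl-2-oxo-2,3,4,4a,5,6-hexahydronaphthalene-1-carboxylate
Product: 18 (3R,4aR,5R,6S)-3-[(tert-butyldimethylsilyl)oxy]-6-[(4-methoxybenzyl)oxy]-4a,5-dimethyl-4,4a,5,6-tetrahydronaphthalen-2(3H)-one, via carboxylic acid 17 (not isolated)
Conditions: SiO2, toluene, 110 °C; then pyridine, piperidine (10 mol %), 90 °C
Reagents that add atoms: none
Why: thermal tert-butyl ester cleavage followed by a Doebner-type decarboxylation of the alkylidene β-keto acid, in which reversible conjugate addition of the amine at C7 makes C1 sp3 so that CO2 can leave and the amine is expelled again, should remove the activating group without touching a stereocentre.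

Step 11
Reactants: 18 (3R,4aR,5R,6S)-3-[(tert-butyldimethylsilyl)oxy]-6-[(4-methoxybenzyl)oxy]-4a,5-dimethyl-4,4a,5,6-tetrahydronaphthalen-2(3H)-one
Product: 19 (3R,4aR,5R,6S)-3-[(tert-butyldimethylsilyl)oxy]-6-hydroxy-4a,5-dimethyl-4,4a,5,6-tetrahydronaphthalen-2(3H)-one
Conditions: DDQ, CH2Cl2/pH 7 buffer, 0 °C
Reagents that add atoms: none
Why: oxidative cleavage of the 4-methoxybenzyl ether should free the C6 hydroxyl while the C3 silyl ether stays, so that only one hydroxyl is open for acylation.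

Step 12
Reactants: 20 (R)-4-benzyl-3-propionyloxazolidin-2-one; 21 acetaldehyde
Product: 22 (R)-4-benzyl-3-[(2R,3S)-3-hydroxy-2-methylbutanoyl]oxazolidin-2-one
Conditions: Bu2BOTf, Et3N, CH2Cl2, −78 → 0 °C; then 21, −78 → 0 °C; pH 7 buffer, MeOH, H2O2
Reagents that add atoms: none
Why: Evans syn aldol reaction, in which the Z boron enolate reacts through a chair transition state on the face left open by the benzyl group, should set both side-chain centres (2R,3S, the later 6S,7S).

Step 13
Reactants: 22 (R)-4-benzyl-3-[(2R,3S)-3-hydroxy-2-methylbutanoyl]oxazolidin-2-one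
Product: 23 (2R,3S)-3-hydroxy-N-methoxy-N,2-dimethylbutanamide
Conditions: MeNH(OMe)·HCl, AlMe3, CH2Cl2, −20 → 0 °C
Reagents that add atoms: N,O-dimethylhydroxylamine hydrochloride, CNOC.Cl
Why: aluminium amide transamidation of the aldol adduct to the Weinreb amide, assisted by the free β-hydroxyl, should release the auxiliary without epimerisation.

Step 14
Reactants: 23 (2R,3S)-3-hydroxy-N-methoxy-N,2-dimethylbutanamide
Product: 24 (2R,3S)-3-[(tert-butyldimethylsilyl)oxy]-N-methoxy-N,2-dimethylbutanamide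
Conditions: TBSOTf, 2,6-lutidine, CH2Cl2, −78 → 0 °C
Reagents that add atoms: tert-butyldimethylsilyl trifluoromethanesulfonate, CC(C)(C)[Si](C)(C)OS(=O)(=O)C(F)(F)F
Why: silylation of the secondary alcohol gives the same protecting group as on C3, so that one final step can remove both.

Step 15
Reactants: 24 (2R,3S)-3-[(tert-butyldimethylsilyl)oxy]-N-methoxy-N,2-dimethylbutanamide
Product: 25 (2R,3S)-3-[(tert-butyldimethylsilyl)oxy]-2-methylbutanal
Conditions: i-Bu2AlH, THF, −78 °C
Reagents that add atoms: none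
Why: Weinreb amide reduction stops at the aldehyde because the chelated tetrahedral intermediate survives until work-up, and the α-centre should not epimerise at low temperature.

Step 16
Reactants: 25 (2R,3S)-3-[(tert-butyldimethylsilyl)oxy]-2-methylbutanal; 26 triethyl 4-phosphonocrotonate
Product: 27 ethyl (2E,4E,6S,7S)-7-[(tert-butyldimethylsilyl)oxy]-6-methylocta-2,4-dienoate
Conditions: LiN(SiMe3)2, THF, −78 → 0 °C
Reagents that add atoms: none
Why: vinylogous Horner–Wadsworth–Emmons olefination with the stabilised phosphonate anion should give the 2E,4E dienoate.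

Step 17
Reactants: 27 ethyl (2E,4E,6S,7S)-7-[(tert-butyldimethylsilyl)oxy]-6-methylocta-2,4-dienoate
Product: 28 (2E,4E,6S,7S)-7-[(tert-butyldimethylsilyl)oxy]-6-methylocta-2,4-dienoic acid
Conditions: LiOH, THF/MeOH/H2O, 23 °C; then 1 M HCl
Reagents that add atoms: lithium hydroxide, [Li+].[OH-]
Why: ester saponification under conditions that leave the secondary silyl ether and the diene geometry unchanged.

Step 18
Reactants: 19 (3R,4aR,5R,6S)-3-[(tert-butyldimethylsilyl)oxy]-6-hydroxy-4a,5-dimethyl-4,4a,5,6-tetrahydronaphthalen-2(3H)-one; 28 (2E,4E,6S,7S)-7-[(tert-butyldimethylsilyl)oxy]-6-methylocta-2,4-dienoic acid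
Product: 30 O6-[(2E,4E,6S,7S)-7-[(tert-butyldimethylsilyl)oxy]-6-methylocta-2,4-dienoyl] derivative of 19, via mixed anhydride 29 (not isolated)
Conditions: 2,4,6-trichlorobenzoyl chloride, Et3N, THF, 23 °C; then 19, DMAP, toluene, 23 °C
Reagents that add atoms: none
Why: Yamaguchi esterification acylates the hindered allylic C6 hydroxyl on oxygen, so the C6 configuration is retained.

Step 19
Reactants: 30 O6-[(2E,4E,6S,7S)-7-[(tert-butyldimethylsilyl)oxy]-6-methylocta-2,4-dienoyl] derivative of 19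
Product: 31 the target, (3R,4aR,5R,6S)-3,6-dihydroxy-4a,5-dimethyl-4,4a,5,6-tetrahydronaphthalen-2(3H)-one esterified at O6 with (2E,4E,6S,7S)-7-hydroxy-6-methylocta-2,4-dienoic acid
Conditions: HF·pyridine, pyridine, THF, 0 → 23 °C
Reagents that add atoms: none
Why: buffered fluoride desilylation should remove both silyl ethers without cleaving the allylic ester or epimerising the α-hydroxy ketone, whose C3 configuration is the stable equatorial one.

**Compound list**

1 | 1,4-dioxaspiro[4.5]dec-6-en-8-one | O=C1C=CC2(CC1)OCCO2 | starting material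
2 | bromomagnesium enolate (C7=C8) of (6R)-6-methyl-1,4-dioxaspiro[4.5]decan-8-one | Br[Mg]OC1=C[C@@H](C)C2(CC1)OCCO2 | intermediate (not isolated)
3 | (6R,7R)-6,7-dimethyl-1,4-dioxaspiro[4.5]decan-8-one | O=C1[C@H](C)[C@@H](C)C2(CC1)OCCO2 | intermediate
4 | (6R,7R,8S)-6,7-dimethyl-1,4-dioxaspiro[4.5]decan-8-ol | O[C@@H]1[C@H](C)[C@@H](C)C2(CC1)OCCO2 | intermediate
5 | (6R,7R,8S)-8-[(4-methoxybenzyl)oxy]-6,7-dimethyl-1,4-dioxaspiro[4.5]decane | COc1ccc(CO[C@@H]2[C@H](C)[C@@H](C)C3(CC2)OCCO3)cc1 | intermediate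
6 | (2R,3R,4S)-4-[(4-methoxybenzyl)oxy]-2,3-dimethylcyclohexan-1-one | COc1ccc(CO[C@@H]2[C@H](C)[C@@H](C)C(=O)CC2)cc1 | intermediate
7 | (4S,5R,6R)-4-[(4-methoxybenzyl)oxy]-5,6-dimethylcyclohex-2-en-1-one | COc1ccc(CO[C@@H]2[C@H](C)[C@@H](C)C(=O)C=C2)cc1 | intermediate
8 | (3R,4S)-4-[(4-methoxybenzyl)oxy]-2,3-dimethylcyclohexa-1,5-dien-1-yl trifluoromethanesulfonate | COc1ccc(CO[C@@H]2[C@H](C)C(C)=C(OS(=O)(=O)C(F)(F)F)C=C2)cc1 | intermediate
9 | (2-tert-butoxy-2-oxoethyl)zinc bromide | CC(C)(C)OC(=O)C[Zn]Br | starting material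
10 | tert-butyl 2-[(3R,4S)-4-[(4-methoxybenzyl)oxy]-2,3-dimethylcyclohexa-1,5-dien-1-yl]acetate | COc1ccc(CO[C@@H]2[C@H](C)C(C)=C(CC(=O)OC(C)(C)C)C=C2)cc1 | intermediate
11 | acryloyl chloride | C=CC(=O)Cl | starting material
12 | tert-butyl 2-[(3R,4S)-4-[(4-methoxybenzyl)oxy]-2,3-dimethylcyclohexa-1,5-dien-1-yl]-3-oxopent-4-enoate (enolisable at C2) | COc1ccc(CO[C@@H]2[C@H](C)C(C)=C(C(C(=O)OC(C)(C)C)C(=O)C=C)C=C2)cc1 | intermediate (not isolated)
13 | lithium enolate (C2–OLi, C2=C3) of tert-butyl (4aR,5R,6S)-6-[(4-methoxybenzyl)oxy]-4a,5-dimethyl-2-oxo-2,3,4,4a,5,6-hexahydronaphthalene-1-carboxylate | COc1ccc(CO[C@H]2C=CC3=C(C(=O)OC(C)(C)C)C(O[Li])=CC[C@]3(C)[C@H]2C)cc1 | intermediate (not isolated)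
14 | tert-butyl (4aR,5R,6S)-2-[(tert-butyldimethylsilyl)oxy]-6-[(4-methoxybenzyl)oxy]-4a,5-dimethyl-4,4a,5,6-tetrahydronaphthalene-1-carboxylate | COc1ccc(CO[C@H]2C=CC3=C(C(=O)OC(C)(C)C)C(O[Si](C)(C)C(C)(C)C)=CC[C@]3(C)[C@H]2C)cc1 | intermediate
15 | 2,3-epoxide of 14, epoxide oxygen on the face opposite to the C4a methyl group | COc1ccc(CO[C@H]2C=CC3=C(C(=O)OC(C)(C)C)[C@]4(O[Si](C)(C)C(C)(C)C)O[C@@H]4C[C@]3(C)[C@H]2C)cc1 | intermediate (not isolated)
16 | tert-butyl (3R,4aR,5R,6S)-3-[(tert-butyldimethylsilyl)oxy]-6-[(4-methoxybenzyl)oxy]-4a,5-dimethyl-2-oxo-2,3,4,4a,5,6-hexahydronaphthalene-1-carboxylate | COc1ccc(CO[C@H]2C=CC3=C(C(=O)OC(C)(C)C)C(=O)[C@H](O[Si](C)(C)C(C)(C)C)C[C@]3(C)[C@H]2C)cc1 | intermediate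
17 | (3R,4aR,5R,6S)-3-[(tert-butyldimethylsilyl)oxy]-6-[(4-methoxybenzyl)oxy]-4a,5-dimethyl-2-oxo-2,3,4,4a,5,6-hexahydronaphthalene-1-carboxylic acid | COc1ccc(CO[C@H]2C=CC3=C(C(=O)O)C(=O)[C@H](O[Si](C)(C)C(C)(C)C)C[C@]3(C)[C@H]2C)cc1 | intermediate (not isolated)
18 | (3R,4aR,5R,6S)-3-[(tert-butyldimethylsilyl)oxy]-6-[(4-methoxybenzyl)oxy]-4a,5-dimethyl-4,4a,5,6-tetrahydronaphthalen-2(3H)-one | COc1ccc(CO[C@H]2C=CC3=CC(=O)[C@H](O[Si](C)(C)C(C)(C)C)C[C@]3(C)[C@H]2C)cc1 | intermediate
19 | (3R,4aR,5R,6S)-3-[(tert-butyldimethylsilyl)oxy]-6-hydroxy-4a,5-dimethyl-4,4a,5,6-tetrahydronaphthalen-2(3H)-one | O[C@H]1C=CC2=CC(=O)[C@H](O[Si](C)(C)C(C)(C)C)C[C@]2(C)[C@H]1C | intermediate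
20 | (R)-4-benzyl-3-propionyloxazolidin-2-one | CCC(=O)N1[C@H](Cc2ccccc2)COC1=O | starting material
21 | acetaldehyde | CC=O | starting material
22 | (R)-4-benzyl-3-[(2R,3S)-3-hydroxy-2-methylbutanoyl]oxazolidin-2-one | C[C@H](O)[C@@H](C)C(=O)N1[C@H](Cc2ccccc2)COC1=O | intermediate
23 | (2R,3S)-3-hydroxy-N-methoxy-N,2-dimethylbutanamide | C[C@H](O)[C@@H](C)C(=O)N(C)OC | intermediate
24 | (2R,3S)-3-[(tert-butyldimethylsilyl)oxy]-N-methoxy-N,2-dimethylbutanamide | C[C@H](O[Si](C)(C)C(C)(C)C)[C@@H](C)C(=O)N(C)OC | intermediate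
25 | (2R,3S)-3-[(tert-butyldimethylsilyl)oxy]-2-methylbutanal | C[C@H](O[Si](C)(C)C(C)(C)C)[C@@H](C)C=O | intermediate
26 | triethyl 4-phosphonocrotonate, ethyl (E)-4-(diethoxyphosphoryl)but-2-enoate | CCOC(=O)/C=C/CP(=O)(OCC)OCC | starting material
27 | ethyl (2E,4E,6S,7S)-7-[(tert-butyldimethylsilyl)oxy]-6-methylocta-2,4-dienoate | C[C@H](O[Si](C)(C)C(C)(C)C)[C@@H](C)/C=C/C=C/C(=O)OCC | intermediate
28 | (2E,4E,6S,7S)-7-[(tert-butyldimethylsilyl)oxy]-6-methylocta-2,4-dienoic acid | C[C@H](O[Si](C)(C)C(C)(C)C)[C@@H](C)/C=C/C=C/C(=O)O | intermediate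
29 | mixed anhydride of 28 with 2,4,6-trichlorobenzoic acid | C[C@H](O[Si](C)(C)C(C)(C)C)[C@@H](C)/C=C/C=C/C(=O)OC(=O)c1c(Cl)cc(Cl)cc1Cl | intermediate (not isolated)
30 | O6-[(2E,4E,6S,7S)-7-[(tert-butyldimethylsilyl)oxy]-6-methylocta-2,4-dienoyl] derivative of 19 | C[C@H](O[Si](C)(C)C(C)(C)C)[C@@H](C)/C=C/C=C/C(=O)O[C@H]1C=CC2=CC(=O)[C@H](O[Si](C)(C)C(C)(C)C)C[C@]2(C)[C@H]1C | intermediate
31 | (3R,4aR,5R,6S)-3,6-dihydroxy-4a,5-dimethyl-4,4a,5,6-tetrahydronaphthalen-2(3H)-one 6-O-[(2E,4E,6S,7S)-7-hydroxy-6-methylocta-2,4-dienoate] | C[C@H](O)[C@@H](C)/C=C/C=C/C(=O)O[C@H]1C=CC2=CC(=O)[C@H](O)C[C@]2(C)[C@H]1C | target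

**Count and risks**

Total step count: 19. Longest linear sequence: 13 steps (steps 1–11, 18, 19).

Most likely to fail:

1. Step 8 (Proposed new method). The enolate may be acylated on oxygen, the vinyl ketone of 12 may be consumed by intermolecular Michael addition, the ring may close through an enolate oxygen, or facial control at C4a may be poor. The fallback sets out from enone 7 and builds ring B by a Robinson annulation. The kinetic lithium enolate of 7 (LiN(i-Pr)2, THF, −78 °C) would be added to 3-(trimethylsilyl)but-3-en-2-one to give the Michael adduct (4S,5R,6R)-4-[(4-methoxybenzyl)oxy]-5,6-dimethyl-6-[3-oxo-2-(trimethylsilyl)butyl]cyclohex-2-en-1-one F1, with the new chain anti to the C5 methyl group. KOH in MeOH would remove silicon and close the ring by aldol condensation onto the enone carbonyl, which should give the dienone (4aR,5R,6S)-6-[(4-methoxybenzyl)oxy]-4a,5-dimethyl-4,4a,5,6-tetrahydronaphthalen-2(3H)-one F2. LiN(i-Pr)2 and TBSOTf would then give the cross-conjugated silyl dienol ether F3, and mCPBA oxidation as in step 9 would return the route at 18.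

2. Step 10. Loss of CO2 from a carboxyl group on an sp2 carbon may not take place under amine catalysis, or the allylic ether may ionise or eliminate on heating. The fallback sets out from 16 and makes C1 sp3 before the carboxyl is removed. Thiophenol and Et3N would add at C7 (1,6-addition) to give the β-keto ester tert-butyl (3R,4aR,5R,6R)-3-[(tert-butyldimethylsilyl)oxy]-6-[(4-methoxybenzyl)oxy]-4a,5-dimethyl-2-oxo-7-(phenylsulfanyl)-1,2,3,4,4a,5,6,7-octahydronaphthalene-1-carboxylate F4. Heating with SiO2 in toluene would cleave the ester and decarboxylate the ordinary β-keto acid to the sulfide (3R,4aR,5R,6R)-3-[(tert-butyldimethylsilyl)oxy]-6-[(4-methoxybenzyl)oxy]-4a,5-dimethyl-7-(phenylsulfanyl)-3,4,4a,5,6,7-hexahydronaphthalen-2(1H)-one F5. DBU would expel thiophenol through the dienolate and return the route at 18.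

3. Step 18. Acylation of the hindered pseudoaxial allylic alcohol may be slow, with isomerisation of the 2,3-double bond of the activated dienoic acid by DMAP or elimination at C6. The fallback sets out from 19 and 25 and builds the dienoate on the core. Alcohol 19 would be acylated with the small diethylphosphonoacetic acid (DCC, DMAP) to give the phosphonoacetate (3R,4aR,5R,6S)-3-[(tert-butyldimethylsilyl)oxy]-4a,5-dimethyl-2-oxo-2,3,4,4a,5,6-hexahydronaphthalen-6-yl 2-(diethoxyphosphoryl)acetate F6. Aldehyde 25 would be homologated with (triphenylphosphoranylidene)acetaldehyde to (2E,4S,5S)-5-[(tert-butyldimethylsilyl)oxy]-4-methylhex-2-enal F7. A Horner–Wadsworth–Emmons reaction of F6 with F7 (LiCl, i-Pr2NEt, MeCN) would return the route at 30.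

Further compounds
F1 | step 8 | (4S,5R,6R)-4-[(4-methoxybenzyl)oxy]-5,6-dimethyl-6-[3-oxo-2-(trimethylsilyl)butyl]cyclohex-2-en-1-one | COc1ccc(CO[C@H]2C=CC(=O)[C@](C)(CC([Si](C)(C)C)C(C)=O)[C@H]2C)cc1
F2 | step 8 | (4aR,5R,6S)-6-[(4-methoxybenzyl)oxy]-4a,5-dimethyl-4,4a,5,6-tetrahydronaphthalen-2(3H)-one | COc1ccc(CO[C@H]2C=CC3=CC(=O)CC[C@]3(C)[C@H]2C)cc1
F3 | step 8 | tert-butyl{[(4aR,5R,6S)-6-[(4-methoxybenzyl)oxy]-4a,5-dimethyl-4,4a,5,6-tetrahydronaphthalen-2-yl]oxy}dimethylsilane | COc1ccc(CO[C@H]2C=CC3=CC(O[Si](C)(C)C(C)(C)C)=CC[C@]3(C)[C@H]2C)cc1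
F4 | step 10 | tert-butyl (3R,4aR,5R,6R)-3-[(tert-butyldimethylsilyl)oxy]-6-[(4-methoxybenzyl)oxy]-4a,5-dimethyl-2-oxo-7-(phenylsulfanyl)-1,2,3,4,4a,5,6,7-octahydronaphthalene-1-carboxylate (epimers at C1 and C7) | COc1ccc(CO[C@H]2C(Sc4ccccc4)C=C3C(C(=O)OC(C)(C)C)C(=O)[C@H](O[Si](C)(C)C(C)(C)C)C[C@]3(C)[C@H]2C)cc1
F5 | step 10 | (3R,4aR,5R,6R)-3-[(tert-butyldimethylsilyl)oxy]-6-[(4-methoxybenzyl)oxy]-4a,5-dimethyl-7-(phenylsulfanyl)-3,4,4a,5,6,7-hexahydronaphthalen-2(1H)-one (epimers at C7) | COc1ccc(CO[C@H]2C(Sc4ccccc4)C=C3CC(=O)[C@H](O[Si](C)(C)C(C)(C)C)C[C@]3(C)[C@H]2C)cc1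
F6 | step 18 | (3R,4aR,5R,6S)-3-[(tert-butyldimethylsilyl)oxy]-4a,5-dimethyl-2-oxo-2,3,4,4a,5,6-hexahydronaphthalen-6-yl 2-(diethoxyphosphoryl)acetate | CCOP(=O)(CC(=O)O[C@H]1C=CC2=CC(=O)[C@H](O[Si](C)(C)C(C)(C)C)C[C@]2(C)[C@H]1C)OCC
F7 | step 18 | (2E,4S,5S)-5-[(tert-butyldimethylsilyl)oxy]-4-methylhex-2-enal | C[C@H](O[Si](C)(C)C(C)(C)C)[C@@H](C)/C=C/C=O
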